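**Retrosynthetic overview**
- Feature: C8a and C4a of ring A are the oxygen-bearing carbon and the β-carbon of the enol ether of a 2-aryl-3,4-dihydro-2H-pyran (ring C, which already holds C2), and C7 and C8 are adjacent oxygenated carbons.
- Late stage: the C7 and C8 methyl ethers come from a catechol, the catechol from its ene-1,2-dione tautomer, the dione from a cis-7,8-diol, and the diol from a cyclic carbonate.
- Key disconnection: C8a–C8 and C6–C7, by [4+2] cycloaddition of the diene C8a=C4a–C5=C6 (a 5-vinyl dihydropyran) with vinylene carbonate (C7–C8).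
- Diene: from Wittig methylenation of the C5 aldehyde, made by Vilsmeier formylation of the dihydropyran; this comes from the lactol of an (S)-δ-lactone, made by asymmetric transfer hydrogenation of the δ-keto acid from the aryl Grignard reagent and glutaric anhydride.
- Ring order: ring B is bought, ring C is closed second (lactonisation, C2 set by the reduction), ring A is built last and then aromatised.

Key step: step 7

Remark: 7 is carried as an anomeric mixture and 14, 15 and 16 as mixtures at the transient centres C7, C8 and C8a (C7/C8 cis), so their SMILES define C2 only.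

**Step 1**
Reactants: 1 5-bromo-1,2,3-trimethoxybenzene; 2 glutaric anhydride
Product: 4 5-oxo-5-(3,4,5-trimethoxyphenyl)pentanoic acid, via 3,4,5-trimethoxyphenylmagnesium bromide 3 (not isolated)
Conditions: Mg, THF, reflux; added to 2 (1.5 equiv), THF, −78 → 0 °C; aq. HCl
Reagents that add atoms: none
Why: Grignard acylation by ring opening of the cyclic anhydride, in which the magnesium keto-carboxylate formed at low temperature with inverse addition is deactivated towards a second addition.

**Step 2**
Reactants: 4 5-oxo-5-(3,4,5-trimethoxyphenyl)pentanoic acid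
Product: 6 (6S)-6-(3,4,5-trimethoxyphenyl)oxan-2-one, via (5S)-5-hydroxy-5-(3,4,5-trimethoxyphenyl)pentanoic acid 5 (not isolated)
Conditions: RuCl[(S,S)-TsDPEN](p-cymene) (1 mol%), HCO2H/Et3N (5:2), 40 °C; evaporate; PPTS (cat.), toluene, 50 °C
Reagents that add atoms: none
Why: Noyori asymmetric transfer hydrogenation of an aryl alkyl ketone, in which the (S,S)-catalyst delivers hydride to the face that gives the (S)-carbinol, followed by lactonisation through acyl substitution, which leaves the carbinol C–O bond and its configuration untouched.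

**Step 3**
Reactants: 6 (6S)-6-(3,4,5-trimethoxyphenyl)oxan-2-one
Product: 7 (6S)-6-(3,4,5-trimethoxyphenyl)oxan-2-ol (anomeric mixture)
Conditions: i-Bu2AlH (1.1 equiv), CH2Cl2, −78 °C; aq. KNaC4H4O6 (potassium sodium tartrate)
Reagents that add atoms: none
Why: Partial reduction of a lactone to the lactol, since the tetrahedral aluminium hemiacetal persists at −78 °C and collapses only on work-up.

**Step 4**
Reactants: 7 (6S)-6-(3,4,5-trimethoxyphenyl)oxan-2-ol
Product: 9 (2S)-2-(3,4,5-trimethoxyphenyl)-3,4-dihydro-2H-pyran, via anomeric mesylate 8 (not isolated)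
Conditions: MsCl, Et3N (excess), THF, 0 °C → reflux
Reagents that add atoms: none
Why: Lactol dehydration by anomeric sulfonylation and amine-promoted elimination through the oxocarbenium ion (the lactol-to-glycal method), run in basic medium so that the benzylic ether and the product enol ether are not exposed to acid.

**Step 5**
Reactants: 9 (2S)-2-(3,4,5-trimethoxyphenyl)-3,4-dihydro-2H-pyran
Product: 11 (2S)-2-(3,4,5-trimethoxyphenyl)-3,4-dihydro-2H-pyran-5-carbaldehyde, via C5 dimethyliminium chloride 10 (not isolated)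
Conditions: POCl3, DMF, 0 °C → rt; ice-cold aq. NaHCO3
Reagents that add atoms: N,N-dimethylformamide, CN(C)C=O; water, O
Why: Vilsmeier–Haack formylation at the nucleophilic β-carbon (C5) of the enol ether, as in the 2-C-formylation of glycals, with the enol ether reacting at 0 °C to room temperature far faster than the trimethoxyphenyl ring and the iminium ion hydrolysed in the bicarbonate quench.

**Step 6**
Reactants: 11 (2S)-2-(3,4,5-trimethoxyphenyl)-3,4-dihydro-2H-pyran-5-carbaldehyde
Product: 12 (2S)-5-ethenyl-2-(3,4,5-trimethoxyphenyl)-3,4-dihydro-2H-pyran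
Conditions: Ph3PCH3Br, KOt-Bu, THF, 0 °C → rt
Reagents that add atoms: methyltriphenylphosphonium bromide, C[P+](c1ccccc1)(c1ccccc1)c1ccccc1.[Br-]
Why: Wittig methylenation of a non-enolisable vinylogous formate aldehyde with the unstabilised ylide, under basic conditions that the enol ether tolerates; the diene should be used at once.

**Step 7**
Reactants: 12 (2S)-5-ethenyl-2-(3,4,5-trimethoxyphenyl)-3,4-dihydro-2H-pyran; 13 vinylene carbonate
Product: 14 (2S)-2-(3,4,5-trimethoxyphenyl)-3,4,6,7,8,8a-hexahydro-2H-chromene-7,8-diyl carbonate (cis-fused cyclic carbonate, mixture at C7, C8 and C8a)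
Conditions: 13 (8 equiv), BHT (cat.), toluene, base-washed sealed tube, 160 °C
Reagents that add atoms: none
Why: A thermal, concerted, suprafacial [4+2] cycloaddition of normal electron demand: the s-cis diene C8a=C4a–C5=C6 of 12, with its HOMO raised by O1 on the C8a terminus, adds across the C=C of 13, forming C8a–C8 and C6–C7 and leaving C4a=C5. The closest known reaction types are the Diels–Alder reactions of vinylene carbonate with 1-oxygenated and cyclic 1,3-dienes and the cycloadditions of 2-vinyl glycals with dienophiles. The six-membered carbocycle that becomes ring A is closed by intermolecular cycloaddition, both sigma bonds forming in the same pericyclic event, and the carbonate ends cis-fused because the Z geometry of the dienophile is retained. C7 and C8 are set cis by the suprafacial addition, C8a relative to them by the endo or exo transition state, and all three relative to C2 by the diene face attacked; none of this is controlled, and none needs to be, because the three centres become sp2 on aromatisation. The only selectivity required is cross-cycloaddition over dimerisation or polymerisation of the diene, which the large excess of dienophile, the radical inhibitor and acid-free glass should secure; the symmetric dienophile leaves no regiochemical question and C2 is remote from every bond change.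

**Step 8**
Reactants: 14 (2S)-hexahydrochromene 7,8-cyclic carbonate
Product: 15 (2S)-2-(3,4,5-trimethoxyphenyl)-3,4,6,7,8,8a-hexahydro-2H-chromene-7,8-diol (cis-diol, mixture at C7, C8 and C8a)
Conditions: K2CO3 (cat.), MeOH, rt
Reagents that add atoms: none
Why: Base-catalysed transesterification of the cyclic carbonate with methanol releases the cis-diol without touching the allylic ether or C2.

**Step 9**
Reactants: 15 (2S)-hexahydrochromene-7,8-diol
Product: 17 (2S)-2-(3,4,5-trimethoxyphenyl)-3,4-dihydro-2H-chromene-7,8-diol, via ene-1,2-dione 16 (not isolated)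
Conditions: DMSO, (CF3CO)2O, CH2Cl2, −78 °C; Et3N, −78 → 0 °C, argon
Reagents that add atoms: none
Why: Swern-type double oxidation with activated DMSO converts the vicinal diol into the 1,2-dione without C–C cleavage, and triethylamine then enolises C7=O towards C6 and C8=O towards C8a, so that the cyclohex-4-ene-1,2-dione tautomerises to the aromatic catechol.

**Step 10**
Reactants: 17 (2S)-2-(3,4,5-trimethoxyphenyl)-3,4-dihydro-2H-chromene-7,8-diol
Product: 18 (2S)-7,8-dimethoxy-2-(3,4,5-trimethoxyphenyl)-3,4-dihydro-2H-chromene ((2S)-7,8,3',4',5'-pentamethoxyflavan)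
Conditions: MeI, K2CO3, acetone, 40 °C, argon (crude 17 used directly)
Reagents that add atoms: iodomethane, CI
Why: Williamson O-methylation of both phenoxides by SN2 on iodomethane, in which the carbonate base also completes any unfinished dione-to-catechol tautomerisation and the benzylic C2–O bond is inert.

**Compound list**
1 | 5-bromo-1,2,3-trimethoxybenzene | COc1cc(Br)cc(OC)c1OC | starting material
2 | glutaric anhydride | O=C1CCCC(=O)O1 | starting material
3 | 3,4,5-trimethoxyphenylmagnesium bromide | COc1cc([Mg]Br)cc(OC)c1OC | intermediate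
4 | 5-oxo-5-(3,4,5-trimethoxyphenyl)pentanoic acid | COc1cc(C(=O)CCCC(=O)O)cc(OC)c1OC | intermediate
5 | (5S)-5-hydroxy-5-(3,4,5-trimethoxyphenyl)pentanoic acid | COc1cc([C@@H](O)CCCC(=O)O)cc(OC)c1OC | intermediate
6 | (6S)-6-(3,4,5-trimethoxyphenyl)oxan-2-one | COc1cc([C@@H]2CCCC(=O)O2)cc(OC)c1OC | intermediate
7 | (6S)-6-(3,4,5-trimethoxyphenyl)oxan-2-ol (anomeric mixture) | COc1cc([C@@H]2CCCC(O)O2)cc(OC)c1OC | intermediate
8 | (6S)-6-(3,4,5-trimethoxyphenyl)oxan-2-yl methanesulfonate (anomeric mesylate) | COc1cc([C@@H]2CCCC(OS(C)(=O)=O)O2)cc(OC)c1OC | intermediate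
9 | (2S)-2-(3,4,5-trimethoxyphenyl)-3,4-dihydro-2H-pyran | COc1cc([C@@H]2CCC=CO2)cc(OC)c1OC | intermediate
10 | N,N-dimethyl-1-[(2S)-2-(3,4,5-trimethoxyphenyl)-3,4-dihydro-2H-pyran-5-yl]methaniminium chloride | COc1cc([C@@H]2CCC(C=[N+](C)C)=CO2)cc(OC)c1OC.[Cl-] | intermediate
11 | (2S)-2-(3,4,5-trimethoxyphenyl)-3,4-dihydro-2H-pyran-5-carbaldehyde | COc1cc([C@@H]2CCC(C=O)=CO2)cc(OC)c1OC | intermediate
12 | (2S)-5-ethenyl-2-(3,4,5-trimethoxyphenyl)-3,4-dihydro-2H-pyran | COc1cc([C@@H]2CCC(C=C)=CO2)cc(OC)c1OC | intermediate
13 | vinylene carbonate (1,3-dioxol-2-one) | O=C1OC=CO1 | starting material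
14 | (2S)-2-(3,4,5-trimethoxyphenyl)-3,4,6,7,8,8a-hexahydro-2H-chromene-7,8-diyl carbonate (cis-fused, mixture at C7, C8, C8a) | COc1cc([C@@H]2CCC3=CCC4OC(=O)OC4C3O2)cc(OC)c1OC | intermediate
15 | (2S)-2-(3,4,5-trimethoxyphenyl)-3,4,6,7,8,8a-hexahydro-2H-chromene-7,8-diol (cis-diol, mixture at C7, C8, C8a) | COc1cc([C@@H]2CCC3=CCC(O)C(O)C3O2)cc(OC)c1OC | intermediate
16 | (2S)-2-(3,4,5-trimethoxyphenyl)-3,4,6,8a-tetrahydro-2H-chromene-7,8-dione | COc1cc([C@@H]2CCC3=CCC(=O)C(=O)C3O2)cc(OC)c1OC | intermediate
17 | (2S)-2-(3,4,5-trimethoxyphenyl)-3,4-dihydro-2H-chromene-7,8-diol | COc1cc([C@@H]2CCc3ccc(O)c(O)c3O2)cc(OC)c1OC | intermediate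
18 | (2S)-7,8-dimethoxy-2-(3,4,5-trimethoxyphenyl)-3,4-dihydro-2H-chromene | COc1cc([C@@H]2CCc3ccc(OC)c(OC)c3O2)cc(OC)c1OC | target

**Total step count:** 10
**Longest linear sequence:** 10 steps (from 1)

**Steps most likely to fail**

1. Step 7. Dimerisation or polymerisation of the electron-rich diene, or its thermal decay, may outrun cross-cycloaddition with the sluggish dienophile. Fallback: ring A is bought instead of built; the route leaves at 1 and returns at 18.
 - Grignard reagent 3 (from 1) is acylated with N-methoxy-N-methylacetamide to give 1-(3,4,5-trimethoxyphenyl)ethanone F1.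
 - Claisen–Schmidt condensation of F1 with commercial 2-hydroxy-3,4-dimethoxybenzaldehyde (COc1ccc(C=O)c(O)c1OC; KOH, EtOH) gives (E)-3-(2-hydroxy-3,4-dimethoxyphenyl)-1-(3,4,5-trimethoxyphenyl)prop-2-en-1-one F2.
 - Hydrogenation of the C=C bond (H2, RhCl(PPh3)3) gives 3-(2-hydroxy-3,4-dimethoxyphenyl)-1-(3,4,5-trimethoxyphenyl)propan-1-one F3.
 - Transfer hydrogenation with RuCl[(R,R)-TsDPEN](p-cymene) in HCO2H/Et3N gives 6-[(3R)-3-hydroxy-3-(3,4,5-trimethoxyphenyl)propyl]-2,3-dimethoxyphenol F4.
 - Mitsunobu cyclisation of F4 (PPh3, DIAD, THF, 0 °C) closes ring C with inversion at the carbinol and gives 18.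

2. Step 9. The double oxidation may stall at the ketol stage, cleave the C7–C8 bond, or carry on past the electron-rich catechol (further oxidation, or alkylation by the activated sulfoxide on warming). Fallback: stepwise oxidation; the route leaves at 15 and returns at 17.
 - The dibutylstannylene acetal of 15 (Bu2SnO, toluene, reflux) is oxidised with N-bromosuccinimide to the ketols (2S)-8-hydroxy-2-(3,4,5-trimethoxyphenyl)-2,3,4,6,8,8a-hexahydrochromen-7-one F5 and (2S)-7-hydroxy-2-(3,4,5-trimethoxyphenyl)-2,3,4,6,7,8a-hexahydrochromen-8-one F6.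
 - Both ketols are oxidised with one equivalent of buffered Dess–Martin periodinane to dione 16.
 - A reductive quench (aq. Na2S2O3) followed by Et3N gives 17.

3. Step 5. Acid released during formylation may hydrate or oligomerise the enol ether or open the product ring, and on warming the trimethoxyphenyl ring may be formylated. Fallback: the C5 carbon substituent is introduced by cross-coupling; the route leaves at 9 and returns at 12, which also makes step 6 unnecessary.
 - Iodination of 9 with N-iodosuccinimide and catalytic AgNO3 in MeCN gives (2S)-5-iodo-2-(3,4,5-trimethoxyphenyl)-3,4-dihydro-2H-pyran F7.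
 - Suzuki–Miyaura coupling of F7 with vinylboronic acid pinacol ester (Pd(PPh3)4, K2CO3, dioxane/H2O, 80 °C) gives 12.

**Further compounds**
F1 | step 7 | 1-(3,4,5-trimethoxyphenyl)ethanone | COc1cc(C(C)=O)cc(OC)c1OC
F2 | step 7 | (E)-3-(2-hydroxy-3,4-dimethoxyphenyl)-1-(3,4,5-trimethoxyphenyl)prop-2-en-1-one | COc1cc(C(=O)/C=C/c2ccc(OC)c(OC)c2O)cc(OC)c1OC
F3 | step 7 | 3-(2-hydroxy-3,4-dimethoxyphenyl)-1-(3,4,5-trimethoxyphenyl)propan-1-one | COc1cc(C(=O)CCc2ccc(OC)c(OC)c2O)cc(OC)c1OC
F4 | step 7 | 6-[(3R)-3-hydroxy-3-(3,4,5-trimethoxyphenyl)propyl]-2,3-dimethoxyphenol | COc1cc([C@H](O)CCc2ccc(OC)c(OC)c2O)cc(OC)c1OC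
F5 | step 9 | (2S)-8-hydroxy-2-(3,4,5-trimethoxyphenyl)-2,3,4,6,8,8a-hexahydrochromen-7-one | COc1cc([C@@H]2CCC3=CCC(=O)C(O)C3O2)cc(OC)c1OC
F6 | step 9 | (2S)-7-hydroxy-2-(3,4,5-trimethoxyphenyl)-2,3,4,6,7,8a-hexahydrochromen-8-one | COc1cc([C@@H]2CCC3=CCC(O)C(=O)C3O2)cc(OC)c1OC
F7 | step 5 | (2S)-5-iodo-2-(3,4,5-trimethoxyphenyl)-3,4-dihydro-2H-pyran | COc1cc([C@@H]2CCC(I)=CO2)cc(OC)c1OC
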